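**Retrosynthetic overview**
1. Cudraphenone D (18) comes from its tris-MOM ether 17 by mild acid. The strategy rests on ring A: C1 (aroyl), C2 (prenyl) and C3 (OH) are contiguous, C4–C6 are unsubstituted CH, and the OH is meta to the ketone.
2. Ring A of 17 is disconnected to furan (15) and aryl alkynyl ketone 14: C1 and C2 are the two alkyne carbons, C3–C6 and the phenol oxygen are furan (Diels–Alder reaction, then opening of the oxygen bridge of 16).
3. Ynone 14 comes from propargylic alcohol 13, made from ring B aldehyde 7 and the acetylide of 5-methylhex-4-en-1-yne (11).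
4. Aldehyde 7 comes from phloroglucinol (1) by MOM protection and two directed ortho-lithiations (prenylation, then formylation); 11 comes from trimethylsilylacetylene (8) and prenyl bromide (3).
5. Ring order: ring B is bought aromatic and dressed first; ring A is formed last from the open-chain alkyne and furan.

Key step: step 8

Remark on the chemistry: the oxygen-bridged cycloadduct 16 is expected to open under the same Lewis acid that forms it, so cycloaddition and aromatization are written as one step; carbinol 13 and bicycle 16 are racemic and the target is achiral.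

**Route**

Step 1
Reactants: 1 phloroglucinol
Product: 2 1,3,5-tris(methoxymethoxy)benzene
Conditions: NaH (3.6 equiv), MOMCl (3.6 equiv), DMF, 0 °C → rt
Reagents that add atoms: chloromethyl methyl ether (MOMCl), COCCl
Why: Williamson-type O-alkylation of the sodium phenoxides by the highly reactive α-chloro ether should give the tris-acetal, whose OMOM groups direct both later lithiations and come off under mild acid.

Step 2
Reactants: 2 1,3,5-tris(methoxymethoxy)benzene, 3 prenyl bromide (1-bromo-3-methylbut-2-ene)
Product: 5 1,3,5-tris(methoxymethoxy)-2-(3-methylbut-2-en-1-yl)benzene, via aryllithium 4 (not isolated)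
Conditions: n-BuLi (1.1 equiv), THF, 0 °C → rt; then CuI (10 mol %), 3, −20 °C → rt
Reagents that add atoms: none
Why: Directed ortho-metalation removes a proton flanked by two coordinating OMOM groups (all three ring CH are equivalent), and the copper-assisted alkylation of the aryllithium should take place at the unhindered primary carbon of the allylic bromide.

Step 3
Reactants: 5 1,3,5-tris(methoxymethoxy)-2-(3-methylbut-2-en-1-yl)benzene
Product: 7 2,4,6-tris(methoxymethoxy)-3-(3-methylbut-2-en-1-yl)benzaldehyde, via aryllithium 6 (not isolated)
Conditions: n-BuLi (1.2 equiv), TMEDA, THF, −20 → 0 °C; then DMF, 0 °C → rt; sat. aq NH4Cl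
Reagents that add atoms: N,N-dimethylformamide (DMF), CN(C)C=O
Why: A second directed ortho-metalation at either of the two equivalent ring CH positions, each again between two OMOM groups, followed by Bouveault-type formylation with DMF, whose tetrahedral adduct releases the aldehyde only on aqueous work-up.

Step 4
Reactants: 8 ethynyltrimethylsilane (trimethylsilylacetylene), 3 prenyl bromide
Product: 10 trimethyl(5-methylhex-4-en-1-yn-1-yl)silane, via alkynylmagnesium bromide 9 (not isolated)
Conditions: EtMgBr (1.05 equiv), THF, 0 → 40 °C; then CuCl (5 mol %), 3, THF, 50 °C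
Reagents that add atoms: none
Why: Copper-catalysed coupling of an alkynyl Grignard reagent with an allylic halide should substitute the γ,γ-dimethylallyl bromide at its primary carbon to give the skipped enyne, the silyl cap preventing a second alkylation.

Step 5
Reactants: 10 trimethyl(5-methylhex-4-en-1-yn-1-yl)silane
Product: 11 5-methylhex-4-en-1-yne
Conditions: K2CO3 (0.2 equiv), MeOH, 0 °C → rt; pentane/H2O partition, pentane distilled off through a Vigreux column
Reagents that add atoms: none
Why: Methoxide-mediated protodesilylation of the alkynylsilane is mild enough not to isomerize the skipped enyne, and the volatile alkyne is kept as a dried, assayed stock solution and never taken to dryness.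

Step 6
Reactants: 11 5-methylhex-4-en-1-yne, 7 2,4,6-tris(methoxymethoxy)-3-(3-methylbut-2-en-1-yl)benzaldehyde
Product: 13 rac-6-methyl-1-[2,4,6-tris(methoxymethoxy)-3-(3-methylbut-2-en-1-yl)phenyl]hept-5-en-2-yn-1-ol, via lithium acetylide 12 (not isolated)
Conditions: 11 (1.3 equiv), n-BuLi (1.25 equiv), THF, −78 °C; then 7, −78 → −20 °C; sat. aq NH4Cl
Reagents that add atoms: none
Why: The terminal alkyne C–H is far more acidic than the CH2 between alkyne and alkene, so n-BuLi should give the acetylide cleanly, and its 1,2-addition to the aldehyde forms a racemic carbinol centre that is erased by the next oxidation.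

Step 7
Reactants: 13 rac-6-methyl-1-[2,4,6-tris(methoxymethoxy)-3-(3-methylbut-2-en-1-yl)phenyl]hept-5-en-2-yn-1-ol
Product: 14 6-methyl-1-[2,4,6-tris(methoxymethoxy)-3-(3-methylbut-2-en-1-yl)phenyl]hept-5-en-2-yn-1-one
Conditions: activated MnO2 (15 equiv), CH2Cl2, rt; filtered through Celite, used at once
Reagents that add atoms: none
Why: MnO2 oxidation of a benzylic and propargylic alcohol runs under neutral heterogeneous conditions that should leave the MOM acetals, both prenyl alkenes and the isomerization-prone CH2 between alkyne and alkene untouched.

Step 8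
Reactants: 14 6-methyl-1-[2,4,6-tris(methoxymethoxy)-3-(3-methylbut-2-en-1-yl)phenyl]hept-5-en-2-yn-1-one, 15 furan
Product: 17 [3-hydroxy-2-(3-methylbut-2-en-1-yl)phenyl][2,4,6-tris(methoxymethoxy)-3-(3-methylbut-2-en-1-yl)phenyl]methanone, via oxanorbornadiene 16 (not isolated)
Conditions: furan (20 equiv), Me2AlCl (2.5 equiv, 1 M in hexanes), CH2Cl2, −78 → −20 °C; cold aq KNaC4H4O6 (potassium sodium tartrate)
Reagents that add atoms: none
Why: Proposed new method: Me2AlCl bound to the ketone oxygen (with an ortho OMOM oxygen as second donor) should lower the LUMO of the ynone enough for furan C2 and C5 to add across the two alkyne carbons, either in a concerted asynchronous [4+2] cycloaddition or, at the stepwise limit, by Friedel–Crafts attack of furan C2 on the β-carbon and collapse of the aluminium allenolate onto the oxocarbenium carbon; this forms two C–C bonds and closes the six-membered carbocycle of ring A as the oxygen-bridged bicycle 16. The closest known reaction type is the aluminium-Lewis-acid-promoted Diels–Alder reaction of furans with propiolates and alkynyl ketones followed by isomerization of the 7-oxanorbornadiene to a phenol, which is established intermolecularly for terminal acetylenic esters and ketones and intramolecularly for furan-tethered β-substituted ynones but not intermolecularly for a β-alkyl aryl ynone. The two bridgehead stereocentres of 16 form as a racemate, their relative configuration is dictated by the bicycle, and both disappear on aromatization. The selectivity that matters is which bridge C–O bond ionizes: cleavage at the bridgehead next to the aroyl-bearing carbon gives a cyclohexadienyl cation with charge on the prenyl-bearing carbon and none on the carbon α to the complexed carbonyl, whereas the other cleavage would place charge on that α-carbon, so the oxygen should stay on the carbon ortho to prenyl and meta to the ketone, and loss of its proton (taken up by an Al–CH3 bond as methane) gives the aluminium phenoxide of 17. This aromatization is irreversible and pulls the reversible furan cycloaddition forward, and because furan is symmetric the addition itself has no regiochemistry. Excess furan, low temperature and the proton-scavenging Al–CH3 bonds are meant to hold back simple conjugate addition of furan, isomerization of the CH2 between alkyne and alkene, loss of MOM groups and chroman formation.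

Step 9
Reactants: 17 [3-hydroxy-2-(3-methylbut-2-en-1-yl)phenyl][2,4,6-tris(methoxymethoxy)-3-(3-methylbut-2-en-1-yl)phenyl]methanone
Product: 18 Cudraphenone D
Conditions: HCl (0.5 M in MeOH), rt, followed closely; aq NaHCO3 quench
Reagents that add atoms: none
Why: Acid-catalysed transacetalization of the three aryl MOM ethers to dimethoxymethane proceeds through an oxocarbenium ion and should be much faster at this acidity than protonation of the trisubstituted alkenes, so the reaction can be stopped before either prenyl group closes onto a neighbouring phenol.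

**Compound list**
1 | phloroglucinol | Oc1cc(O)cc(O)c1 | starting material
2 | 1,3,5-tris(methoxymethoxy)benzene | COCOc1cc(OCOC)cc(OCOC)c1 | intermediate
3 | prenyl bromide (1-bromo-3-methylbut-2-ene) | CC(C)=CCBr | starting material
4 | [2,4,6-tris(methoxymethoxy)phenyl]lithium (formed in the flask, not isolated) | [Li]c1c(OCOC)cc(OCOC)cc1OCOC | intermediate
5 | 1,3,5-tris(methoxymethoxy)-2-(3-methylbut-2-en-1-yl)benzene | COCOc1cc(OCOC)c(CC=C(C)C)c(OCOC)c1 | intermediate
6 | [2,4,6-tris(methoxymethoxy)-3-(3-methylbut-2-en-1-yl)phenyl]lithium (formed in the flask, not isolated) | [Li]c1c(OCOC)cc(OCOC)c(CC=C(C)C)c1OCOC | intermediate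
7 | 2,4,6-tris(methoxymethoxy)-3-(3-methylbut-2-en-1-yl)benzaldehyde | COCOc1cc(OCOC)c(CC=C(C)C)c(OCOC)c1C=O | intermediate
8 | ethynyltrimethylsilane (trimethylsilylacetylene) | C#C[Si](C)(C)C | starting material
9 | [(trimethylsilyl)ethynyl]magnesium bromide (formed in the flask, not isolated) | C[Si](C)(C)C#C[Mg]Br | intermediate
10 | trimethyl(5-methylhex-4-en-1-yn-1-yl)silane | CC(C)=CCC#C[Si](C)(C)C | intermediate
11 | 5-methylhex-4-en-1-yne | C#CCC=C(C)C | intermediate
12 | (5-methylhex-4-en-1-yn-1-yl)lithium (formed in the flask, not isolated) | [Li]C#CCC=C(C)C | intermediate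
13 | rac-6-methyl-1-[2,4,6-tris(methoxymethoxy)-3-(3-methylbut-2-en-1-yl)phenyl]hept-5-en-2-yn-1-ol (racemic at the carbinol carbon) | COCOc1cc(OCOC)c(CC=C(C)C)c(OCOC)c1C(O)C#CCC=C(C)C | intermediate
14 | 6-methyl-1-[2,4,6-tris(methoxymethoxy)-3-(3-methylbut-2-en-1-yl)phenyl]hept-5-en-2-yn-1-one | COCOc1cc(OCOC)c(CC=C(C)C)c(OCOC)c1C(=O)C#CCC=C(C)C | intermediate
15 | furan | c1ccoc1 | starting material
16 | rac-[(1R,4S)-3-(3-methylbut-2-en-1-yl)-7-oxabicyclo[2.2.1]hepta-2,5-dien-2-yl][2,4,6-tris(methoxymethoxy)-3-(3-methylbut-2-en-1-yl)phenyl]methanone (racemic, one enantiomer drawn; not isolated) | O=C(C1=C(CC=C(C)C)[C@@H]2C=C[C@H]1O2)c1c(OCOC)cc(OCOC)c(CC=C(C)C)c1OCOC | intermediate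
17 | [3-hydroxy-2-(3-methylbut-2-en-1-yl)phenyl][2,4,6-tris(methoxymethoxy)-3-(3-methylbut-2-en-1-yl)phenyl]methanone | CC(C)=CCc1c(O)cccc1C(=O)c1c(OCOC)cc(OCOC)c(CC=C(C)C)c1OCOC | intermediate
18 | Cudraphenone D, [3-hydroxy-2-(3-methylbut-2-en-1-yl)phenyl][2,4,6-trihydroxy-3-(3-methylbut-2-en-1-yl)phenyl]methanone | CC(C)=CCc1c(O)cccc1C(=O)c1c(O)cc(O)c(CC=C(C)C)c1O | target

**Step count**
Total: 9 steps. Longest linear sequence: 7 steps (1, 2, 3, 6, 7, 8, 9 from phloroglucinol); the alkyne branch (steps 4, 5) joins at step 6.

**Steps most likely to fail**

1. Step 8 (proposed new method). Several processes could defeat it: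
 - the β-alkyl ynone may be too weak a dienophile, so that cycloaddition does not outrun cycloreversion;
 - furan may add in a conjugate sense and stop at the furyl enone after proton loss;
 - the aluminium reagent may transfer chloride or methyl to the ynone, isomerize the skipped enynone to an allenyl ketone, or strip MOM groups;
 - the bridge may fail to ionize at low temperature.

 Fallback, known chemistry throughout: it sets out from aldehyde 7 (with prenyl bromide 3 and bought 3-bromophenol) and comes back to the route at 18, with ring A taken from an aromatic precursor instead of being built. 3-Bromophenol would be protected with NaH and MOMCl to give 1-bromo-3-(methoxymethoxy)benzene F1. LiN(i-Pr)2 in THF at −78 °C removes the proton between bromine and OMOM to give [2-bromo-6-(methoxymethoxy)phenyl]lithium F2, which is alkylated with 3 in the presence of catalytic CuBr·SMe2 to 1-bromo-3-(methoxymethoxy)-2-(3-methylbut-2-en-1-yl)benzene F3. Bromine–lithium exchange with n-BuLi at −78 °C gives [3-(methoxymethoxy)-2-(3-methylbut-2-en-1-yl)phenyl]lithium F4, which adds to aldehyde 7 to give, after NH4Cl quench, the racemic diaryl carbinol [3-(methoxymethoxy)-2-(3-methylbut-2-en-1-yl)phenyl][2,4,6-tris(methoxymethoxy)-3-(3-methylbut-2-en-1-yl)phenyl]methanol F5. Oxidation with Dess–Martin periodinane buffered by NaHCO3 gives the tetra-MOM benzophenone F6, and the conditions of step 9 remove all four MOM groups to give 18.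

2. Step 9. Protonation of a prenyl alkene and ring closure onto the neighbouring phenol (chroman formation), or hydration of the alkene, may compete with cleavage of the slowest MOM ether, the one between the ring CH and the prenyl group.

 Fallback: it sets out from 17 and comes back at 18, and replaces protic acetal solvolysis by a base-buffered exchange of the acetals for silyl ethers followed by neutral hydrolysis. Treatment of 17 with Me3SiOTf and 2,2′-bipyridyl in MeCN at 0 °C → rt should convert the three aryl MOM ethers (and the free ring A phenol) into the tetrakis(trimethylsilyl) ether of Cudraphenone D F7, a known reaction type for aromatic MOM ethers that never exposes the alkenes to Brønsted acid. Addition of water at rt then hydrolyses the aryl silyl ethers to 18.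

3. Step 3. Deprotonation of the benzylic and allylic CH2 of the prenyl group, which is also flanked by two OMOM groups, may compete with ring metalation and lead to side-chain formylation or alkene migration.

 Fallback: it sets out from 2 and comes back at 7, and replaces deprotonation by site-specific bromine–lithium exchange. NBS (2 equiv, MeCN, 0 °C) should convert 2 into 2,4-dibromo-1,3,5-tris(methoxymethoxy)benzene F8. One equivalent of n-BuLi at −78 °C gives [3-bromo-2,4,6-tris(methoxymethoxy)phenyl]lithium F9, which is prenylated with 3 (catalytic CuI) to 2-bromo-1,3,5-tris(methoxymethoxy)-4-(3-methylbut-2-en-1-yl)benzene F10. A second exchange with n-BuLi at −78 °C, too fast for side-chain deprotonation to compete, gives aryllithium 6, which is formylated with DMF as in step 3 to give 7.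

**Further compounds**
F1 | step 8 | 1-bromo-3-(methoxymethoxy)benzene | COCOc1cccc(Br)c1
F2 | step 8 | [2-bromo-6-(methoxymethoxy)phenyl]lithium | [Li]c1c(Br)cccc1OCOC
F3 | step 8 | 1-bromo-3-(methoxymethoxy)-2-(3-methylbut-2-en-1-yl)benzene | COCOc1cccc(Br)c1CC=C(C)C
F4 | step 8 | [3-(methoxymethoxy)-2-(3-methylbut-2-en-1-yl)phenyl]lithium | [Li]c1cccc(OCOC)c1CC=C(C)C
F5 | step 8 | rac-[3-(methoxymethoxy)-2-(3-methylbut-2-en-1-yl)phenyl][2,4,6-tris(methoxymethoxy)-3-(3-methylbut-2-en-1-yl)phenyl]methanol | COCOc1cccc(C(O)c2c(OCOC)cc(OCOC)c(CC=C(C)C)c2OCOC)c1CC=C(C)C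
F6 | step 8 | [3-(methoxymethoxy)-2-(3-methylbut-2-en-1-yl)phenyl][2,4,6-tris(methoxymethoxy)-3-(3-methylbut-2-en-1-yl)phenyl]methanone | COCOc1cccc(C(=O)c2c(OCOC)cc(OCOC)c(CC=C(C)C)c2OCOC)c1CC=C(C)C
F7 | step 9 | tetrakis(trimethylsilyl) ether of Cudraphenone D | CC(C)=CCc1c(O[Si](C)(C)C)cccc1C(=O)c1c(O[Si](C)(C)C)cc(O[Si](C)(C)C)c(CC=C(C)C)c1O[Si](C)(C)C
F8 | step 3 | 2,4-dibromo-1,3,5-tris(methoxymethoxy)benzene | COCOc1cc(OCOC)c(Br)c(OCOC)c1Br
F9 | step 3 | [3-bromo-2,4,6-tris(methoxymethoxy)phenyl]lithium | [Li]c1c(OCOC)cc(OCOC)c(Br)c1OCOC
F10 | step 3 | 2-bromo-1,3,5-tris(methoxymethoxy)-4-(3-methylbut-2-en-1-yl)benzene | COCOc1cc(OCOC)c(CC=C(C)C)c(OCOC)c1Br
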